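(The runs are calculated on assumed constants; the scatter is artificial.)

| setting | Sunday's | Wednesday's | flask |
|---|---|---|---|
| substrate | 0.82 M | 0.82 M | 0.82 M |
| first nucleophile | 0.574 M | 1.1 M | 0.574 M |
| second nucleophile | 0.492 M | 0.492 M | 0.492 M |
| remark | the very flask that is asked about, followed so far | run made earlier |  |
| time |  |  | 25 h |

| run | time / h | target / % | substrate / % |
|---|---|---|---|
| Sunday's | 0.100 | 13.3 | 73.6 |
| Sunday's | 0.333 | 24.9 | 36.2 |
| Sunday's | 1.00 | 20.5 | 4.7 |
| Sunday's | 3.00 | 7.1 | 0 |
| Sunday's | 10.0 | 1.7 | 0 |
| Wednesday's | 0.100 | 17.4 | 73.5 |
| Wednesday's | 0.333 | 34.2 | 35.7 |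
| Wednesday's | 1.00 | 31.8 | 4.7 |
| Wednesday's | 3.00 | 17.7 | 0 |
| Wednesday's | 10.0 | 11.1 | 0.1 |

(scatter of a reading: 0.3 percentage points)

- time, not beyond 25 h, at which the flask holds most target
- the amount of target, in percent of the substrate charged, at that time
- the first time at which target reaches 7.7 %, in the same percent



Slowness sits at the start: at 0.333 h Sunday's run keeps 36.2 % of its substrate and Wednesday's keeps 35.7 %, although first nucleophile stood at 0.574 M against 1.1 M. I read a rate-limiting step to an intermediate, first order, with constant 3.07 /h.

What does the first nucleophile change, then? The split of that intermediate. Target per substrate lost at 0.100 h reads 0.504 on Sunday and 0.657 on Wednesday. Writing the share as first nucleophile over first nucleophile plus a constant defines the half-capture concentration, the level of first nucleophile at which target takes as much intermediate as the competing exits together: 0.565 M from Sunday. Wednesday, with its different charge, gives 0.575 M, which agrees.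

Where is it weak? It is read early, against the charged first nucleophile, and the run consumes that nucleophile, so I treat the share as a starting value.

And the other end? Between 0.333 h and 1.00 h, Sunday's target made by that share, less the observed change, gives a loss constant of 1.34 /h. Joining rise and decay as consecutive first-order steps, I get a peak time of 0.480 h and a peak of 26.5 %. The rise alone reaches the level at 0.0541 h.

The forecast says 26 % at 0.5 h, and the level at 0.053 h, close to my figures but not identical: “The mechanism is unclear, but that doesn't matter before the peak.”

The flask peaks at 25.6 % at 0.450 h and reaches the level at 0.0502 h.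

    substrate → intermediate (k = 8.60 × 10⁻⁴ /s)
    first nucleophile + intermediate → target (k = 0.160 /M/s)
    second nucleophile + intermediate → other capture product (k = 0.0160 /M/s)
    intermediate → solvolysis product (k = 0.0440 /s)
    second nucleophile + target → over-reaction product (k = 9.60 × 10⁻⁴ /M/s)
    intermediate → side product (k = 0.0110 /s)
    intermediate → decomposed reagent (k = 3.00 × 10⁻⁴ /s)

On this flask the half-capture concentration, at the charge of 0.574 M, returns the early share of 0.504 by construction. The neighbouring flask charges 0.14 M of first nucleophile, which gives a starting share of 0.198. I keep the rise and decay constants, so the peak scales with the share, and 25.6 % becomes 10.1 %. The neighbouring flask gives 8.27 %, and at 25.0 h its first nucleophile stands at 16.4 % of its charge.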